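We count in one unit, the log-unit: the natural logarithm of starting material charged over starting material left, which turns the fraction left into a sum of rates.

| flask | starting material | free enzyme | temperature | time |
|---|---|---|---|---|
| north-east | 2.0 mM | 0.32 µM | 52 °C | 40 s |
| south | 2.0 mM | 0.32 µM | 37 °C | 40 s |

    target + free enzyme ⇌ isomer of the product + free enzyme, rate k1*[free enzyme]*[target] forward; the back reaction follows from the equilibrium constant (K1 = 0.43, k1 = 2.7 × 10⁵ L mol⁻¹ s⁻¹, Ea1 = 18.0 kJ mol⁻¹, ΔH1 = −49.0 kJ mol⁻¹)
    complex → free enzyme + target (k2 = 450 s⁻¹, Ea2 = 50.0 kJ mol⁻¹)
    starting material + free enzyme ⇌ complex (K3 = 220 L mol⁻¹, k3 = 9.7 × 10⁶ L mol⁻¹ s⁻¹, Ea3 = 12.0 kJ mol⁻¹, ΔH3 = −6.00 kJ mol⁻¹)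
    free enzyme → unfolded enzyme (k4 = 0.0027 s⁻¹, Ea4 = 286 kJ mol⁻¹)
    (constants at 37 °C)

- the constants hold at 37 °C; other temperatures follow from the activation energies and enthalpies

- the best flask by amount of target, in percent of the starting material charged; "all alike" if 1.5 percentage points covers them all (north-east / south / all alike)
- amount of target at the end, in percent of the starting material charged, north-east
- amount of target at the end, in percent of the starting material charged, south

1. With the complex in steady state, the log-unit grows at a[free enzyme], a pseudo-first-order constant for the starting material. Here a is the breakdown constant of the complex over Km, and Km is the falling-back plus breakdown constants over the binding constant. Km is 4.59 mM in south. North-east has a breakdown constant of 1100 s⁻¹ and a Km of 5.15 mM.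

2. At the start, [free enzyme] is the share Km/(Km+[starting material]) of the charge: 69.7% in south, 72.0% in north-east. The rate therefore opens at 0.0218 s⁻¹ in south and 0.0492 s⁻¹ in north-east, faster there than in south.

3. Unfolding takes enzyme at its constant times the same [free enzyme], 0.0027 s⁻¹ in south and 0.450 s⁻¹ in north-east. While the complex stays in steady state, each log-unit therefore costs a set amount of enzyme, and saturation cancels. The enzyme budget is a times the charge over the unfolding constant, the log-units a charge earns before it has unfolded: 0.152 in north-east, 11.6 in south.

4. In north-east the enzyme lasts about 3.09 s, far less than 40 s, so we take the budget as used up: 85.9% left, 14.1% made.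

5. In south the opening rate over 40 s asks 0.874 log-units, far below the budget. By the end of south, unfolding multiplies the rate by a factor 0.928, and the falling [starting material] frees enzyme, a factor 1.21. The mean of the opening and closing rates gives 0.929 log-units, so 39.5% is left in south.

6. If what is made splits at each flask's equilibrium constant of step one, target is 42.3% in south and 12.0% in north-east, so in our reckoning south gives more than north-east.

The forecast says south, with 12.9% in north-east and 44.1% in south, both above our split; of south it says: “Isomerisation is fast and lags only slightly”.

The simulation gives south, with 12.9% in north-east and 44.0% in south. In north-east, half of the breakdown of complex up to the end was done by 2.00 s, far sooner than 40 s, and the flask stopped near its budget of 0.152, with 86% of the starting material left and free enzyme at 0% of the catalyst charged. In south, free enzyme stood at 78.5% at 40.0 s, with 0.939 log-units earned of 11.6.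

A neighbour of north-east is charged with 1.3 × 10⁻⁴ mM of free enzyme. Its budget is 0.0617, which leaves 94.0%. That flask shows 94% of the starting material left and 5.72% target.

(The constants used here come from no measurement; no experiment stands behind them.)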